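**Retrosynthetic overview**

1. Target 37 ⇐ bis-silyl ether 36 ⇐ seco bis-iodide 34. The ten-membered carbocycle (C1–C10) is closed last at C3–C4, the bond linking the C3 methylene to C4, the methyl-bearing carbon of the Z C4=C5 olefin; it lies across the ring from stereocentres C6–C9 and from all oxygenated carbons (alkylzinc/alkenyl iodide Negishi coupling).
2. 34 ⇐ γ-lactone alcohol 26 by C9 acylation, PMB removal, C3 iodination and C8 isobutyrylation; 26 ⇐ δ-lactone adduct 25 by translactonisation from O9 to O6.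
3. 25 ⇐ α-(bromomethyl) δ-lactone 19 + (Z)-3-iodobut-2-enal 23 by zinc Barbier allylation: C6–C7 bond, with C6 and C7 set under control of the temporary O9–C12 ring.
4. 19 ⇐ ring-closing metathesis of 2-(bromomethyl)acrylate 18 ⇐ alcohol 15 ⇐ Z-alkenyl iodide 8 + (S)-aldehyde 12 (chelation-controlled addition sets C9; C8 comes from (S)-but-3-ene-1,2-diol).
5. Ring order: temporary δ-lactone (RCM), then the γ-lactone (translactonisation), then the ten-membered carbocycle (Negishi).

Key step: step 22

Assumption: germacrane numbering is used (ring C1–C10; lactone O–C12(=O)–C11(=C13) across C6/C7; C14 = CH2O on C10; C15 = CH3 on C4), and (S)-but-3-ene-1,2-diol and 2-(bromomethyl)acrylic acid are taken as purchasable, replacing a tartrate/acrylate start because an open-chain allyl reagent would not control C6/C7 reliably.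

**Route**

Step 1
Reactants: 1 but-3-yn-1-ol
Product: 2 1-[(but-3-yn-1-yloxy)methyl]-4-methoxybenzene
Conditions: NaH, PMBCl, Bu4NI (cat.), THF/DMF, 0 °C to rt
Reagents that add atoms: 4-methoxybenzyl chloride, COc1ccc(CCl)cc1
Why: Williamson etherification of the primary alkoxide should give the PMB ether that masks the future C3 oxygen.

Step 2
Reactants: 2 1-[(but-3-yn-1-yloxy)methyl]-4-methoxybenzene; 3 paraformaldehyde
Product: 5 5-[(4-methoxybenzyl)oxy]pent-2-yn-1-ol, via lithium acetylide 4 (not isolated)
Conditions: n-BuLi, THF, −78 °C; (CH2O)n, −78 °C to rt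
Reagents that add atoms: none
Why: Addition of the lithium acetylide to formaldehyde (alkyne hydroxymethylation) should install C14 as a propargylic alcohol.

Step 3
Reactants: 5 5-[(4-methoxybenzyl)oxy]pent-2-yn-1-ol
Product: 6 (Z)-5-[(4-methoxybenzyl)oxy]-2-(tributylstannyl)pent-2-en-1-ol
Conditions: Bu3SnH, [Cp*RuCl]4 (cat.), CH2Cl2, rt
Reagents that add atoms: tributyltin hydride, CCCC[SnH](CCCC)CCCC
Why: Hydroxyl-directed ruthenium-catalysed trans-hydrostannation should place tin on the alkyne carbon next to the carbinol and hydrogen anti to it, which fixes the later C1=C10 geometry.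

Step 4
Reactants: 6 (Z)-5-[(4-methoxybenzyl)oxy]-2-(tributylstannyl)pent-2-en-1-ol
Product: 7 (Z)-2-iodo-5-[(4-methoxybenzyl)oxy]pent-2-en-1-ol
Conditions: I2, CH2Cl2, 0 °C
Reagents that add atoms: iodine, II
Why: Iododestannylation proceeds with retention of olefin geometry, so iodine should end cis to the CH2CH2OPMB chain.

Step 5
Reactants: 7 (Z)-2-iodo-5-[(4-methoxybenzyl)oxy]pent-2-en-1-ol
Product: 8 (Z)-tert-butyl({2-iodo-5-[(4-methoxybenzyl)oxy]pent-2-en-1-yl}oxy)dimethylsilane
Conditions: TBSCl, imidazole, CH2Cl2, rt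
Reagents that add atoms: tert-butyldimethylsilyl chloride, CC(C)(C)[Si](C)(C)Cl
Why: Standard silylation of the primary allylic alcohol protects C14–OH for the organometallic step and to the end of the route.

Step 6
Reactants: 9 (S)-but-3-ene-1,2-diol
Product: 10 (4S)-2-(4-methoxyphenyl)-4-vinyl-1,3-dioxolane (both C2 epimers)
Conditions: 4-MeOC6H4CH(OMe)2, CSA (cat.), CH2Cl2, rt
Reagents that add atoms: 4-methoxybenzaldehyde dimethyl acetal, COC(OC)c1ccc(OC)cc1
Why: Acid-catalysed transacetalisation of the 1,2-diol should give the p-methoxybenzylidene acetal without touching the stereocentre (future C8).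

Step 7
Reactants: 10 (4S)-2-(4-methoxyphenyl)-4-vinyl-1,3-dioxolane
Product: 11 (S)-2-[(4-methoxybenzyl)oxy]but-3-en-1-ol
Conditions: DIBAL-H, CH2Cl2, −78 to 0 °C
Reagents that add atoms: none
Why: Reductive acetal opening: aluminium coordinates the less hindered primary oxygen and cleaves that C–O bond, so the PMB group should remain on the secondary oxygen.

Step 8
Reactants: 11 (S)-2-[(4-methoxybenzyl)oxy]but-3-en-1-ol
Product: 12 (S)-2-[(4-methoxybenzyl)oxy]but-3-enal
Conditions: Dess–Martin periodinane, CH2Cl2, 0 °C; used crude at once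
Reagents that add atoms: none
Why: Dess–Martin oxidation is mild and non-basic, so the α-alkoxy β,γ-unsaturated aldehyde should form without epimerisation or conjugation if used immediately.

Step 9
Reactants: 8 (Z)-tert-butyl({2-iodo-5-[(4-methoxybenzyl)oxy]pent-2-en-1-yl}oxy)dimethylsilane; 12 (S)-2-[(4-methoxybenzyl)oxy]but-3-enal
Product: 15 (3S,4S,5Z)-5-{[(tert-butyldimethylsilyl)oxy]methyl}-3,8-bis[(4-methoxybenzyl)oxy]octa-1,5-dien-4-ol, via alkenyllithium 13 (not isolated), via alkenylmagnesium bromide 14 (not isolated)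
Conditions: 8, t-BuLi (2 equiv), Et2O, −78 °C; MgBr2·OEt2; then 12, CH2Cl2/Et2O, −78 °C
Reagents that add atoms: none
Why: Iodine–lithium exchange with retention, transmetalation to magnesium and Cram-chelate 1,2-addition: magnesium bridges the carbonyl and the α-OPMB oxygen and the alkenyl group attacks opposite the vinyl substituent, which should give the 3,4-syn alcohol (new C9 stereocentre) with the Z olefin carried over from 8.

Step 10
Reactants: 15 (3S,4S,5Z)-5-{[(tert-butyldimethylsilyl)oxy]methyl}-3,8-bis[(4-methoxybenzyl)oxy]octa-1,5-dien-4-ol; 16 2-(bromomethyl)acrylic acid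
Product: 18 (3S,4S,5Z)-5-{[(tert-butyldimethylsilyl)oxy]methyl}-3,8-bis[(4-methoxybenzyl)oxy]octa-1,5-dien-4-yl 2-(bromomethyl)acrylate, via acid chloride 17 (not isolated)
Conditions: 16, (COCl)2, DMF (cat.), CH2Cl2, 0 °C; concentrate; then 15, 2,6-lutidine, CH2Cl2, −20 °C to rt
Reagents that add atoms: none
Why: Acylation of the secondary alcohol by the acid chloride with a hindered, non-nucleophilic base should avoid SN2′ attack of an amine on the allylic bromide.

Step 11
Reactants: 18 (3S,4S,5Z)-5-{[(tert-butyldimethylsilyl)oxy]methyl}-3,8-bis[(4-methoxybenzyl)oxy]octa-1,5-dien-4-yl 2-(bromomethyl)acrylate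
Product: 19 (5S,6S)-3-(bromomethyl)-6-[(Z)-1-{[(tert-butyldimethylsilyl)oxy]methyl}-4-[(4-methoxybenzyl)oxy]but-1-en-1-yl]-5-[(4-methoxybenzyl)oxy]-5,6-dihydro-2H-pyran-2-one
Conditions: Grubbs II (cat.), toluene (5 mM), 80 °C
Reagents that add atoms: none
Why: Ring-closing metathesis between the terminal vinyl group and the 1,1-disubstituted acrylate should close the six-membered unsaturated lactone (C7=C11), the trisubstituted C1=C10 olefin being too hindered to compete.

Step 12
Reactants: 20 but-2-yn-1-ol
Product: 22 (Z)-3-iodobut-2-en-1-ol, via sodium alkenylalanate 21 (not isolated)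
Conditions: Red-Al, THF, 0 °C to rt; I2, −78 to 0 °C
Reagents that add atoms: iodine, II
Why: Trans-hydroalumination of the propargylic alcohol through a five-membered alkoxyalanate places aluminium on C3 cis to the CH2O group, and iodinolysis with retention should give the Z-iodide.

Step 13
Reactants: 22 (Z)-3-iodobut-2-en-1-ol
Product: 23 (Z)-3-iodobut-2-enal
Conditions: MnO2, CH2Cl2, rt, dark; used at once
Reagents that add atoms: none
Why: Neutral allylic oxidation with manganese dioxide should give the enal without Z to E isomerisation if light and acid are excluded.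

Step 14
Reactants: 19 α-(bromomethyl) δ-lactone (as in step 11); 23 (Z)-3-iodobut-2-enal
Product: 25 δ-lactone adduct: (5S,6S)-3-methylenetetrahydropyran-2-one carrying at C4 the (Z)-1-hydroxy-3-iodobut-2-en-1-yl group trans to the 5-OPMB group (C6 and C7 of the target set), via allylzinc bromide 24 (not isolated)
Conditions: Zn dust, sat. aq NH4Cl/THF, 0 °C to rt
Reagents that add atoms: none
Why: Barbier-type zinc 2-(alkoxycarbonyl)allylation: the allylzinc adds through C7 (SE2′) in a closed chair transition state in which the lactone ring holds C8 trans to the CH2Zn terminus (E-crotyl-like, so 6,7-anti is expected) and the aldehyde approaches C7 anti to the pseudoaxial C8–OPMB group and the C9 side chain, which sets C7 and C6 relative to C8/C9.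

Step 15
Reactants: 25 δ-lactone adduct
Product: 26 (4S,5S)-4-[(1S,2S,3Z)-3-{[(tert-butyldimethylsilyl)oxy]methyl}-2-hydroxy-1,6-bis[(4-methoxybenzyl)oxy]hex-3-en-1-yl]-5-[(Z)-2-iodoprop-1-en-1-yl]-3-methylenedihydrofuran-2(3H)-one
Conditions: CSA (cat.), CH2Cl2, rt
Reagents that add atoms: none
Why: Acid-catalysed translactonisation: the C6 hydroxyl attacks C12 to give the more stable trans-disubstituted γ-lactone and releases the C9 hydroxyl, with no stereocentre touched.

Step 16
Reactants: 27 2-hydroxy-2-methylpropanoic acid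
Product: 28 triethylsilyl 2-methyl-2-[(triethylsilyl)oxy]propanoate
Conditions: TESOTf (2.2 equiv), 2,6-lutidine, CH2Cl2, 0 °C
Reagents that add atoms: triethylsilyl trifluoromethanesulfonate, CC[Si](CC)(CC)OS(=O)(=O)C(F)(F)F
Why: The silyl triflate should silylate both the carboxylic acid and the hindered tertiary alcohol.

Step 17
Reactants: 28 triethylsilyl 2-methyl-2-[(triethylsilyl)oxy]propanoate
Product: 29 2-methyl-2-[(triethylsilyl)oxy]propanoyl chloride
Conditions: (COCl)2, DMF (cat.), CH2Cl2, 0 °C to rt; used crude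
Reagents that add atoms: oxalyl chloride, O=C(Cl)C(=O)Cl
Why: Silyl esters are converted by oxalyl chloride/DMF into acid chlorides under neutral conditions (no HCl is formed), so the tertiary silyl ether should survive.

Step 18
Reactants: 26 γ-lactone alcohol (as in step 15); 29 2-methyl-2-[(triethylsilyl)oxy]propanoyl chloride
Product: 30 C9 2-methyl-2-[(triethylsilyl)oxy]propanoate of 26
Conditions: DMAP, CH2Cl2, 0 °C to rt
Reagents that add atoms: none
Why: DMAP-mediated acylation puts the hindered acyl group on the only free hydroxyl (C9) while C8 is still blocked as its PMB ether, so the two esters cannot be interchanged.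

Step 19
Reactants: 30 C9 ester
Product: 31 C3,C8-diol (both PMB groups removed)
Conditions: DDQ, CH2Cl2/pH 7 buffer, 0 °C to rt
Reagents that add atoms: none
Why: Oxidative cleavage of both p-methoxybenzyl ethers with DDQ under buffered conditions should leave the silyl ethers, esters, lactone and alkenyl iodide intact.

Step 20
Reactants: 31 C3,C8-diol
Product: 32 C3 iodide with free C8 hydroxyl
Conditions: PPh3, I2, imidazole (premixed), CH2Cl2, 0 °C
Reagents that add atoms: iodine, II
Why: Appel iodination is selective for the unhindered primary C3 alcohol over the hindered secondary C8 alcohol.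

Step 21
Reactants: 32 C3 iodide with free C8 hydroxyl; 33 isobutyric anhydride
Product: 34 seco bis-iodide: (4S,5S)-lactone with C8 isobutyrate, C9 2-methyl-2-(triethylsilyloxy)propanoate, C14 OTBS, primary iodide at C3 and Z-alkenyl iodide at C4
Conditions: (i-PrCO)2O, Et3N, DMAP (cat.), CH2Cl2, 0 °C
Reagents that add atoms: none
Why: DMAP-catalysed acylation of the C8 alcohol should be faster than migration of the hindered C9 ester or alkylation of the amine by the primary iodide.

Step 22
Reactants: 34 seco bis-iodide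
Product: 36 bis-silyl ether of the target (ten-membered ring closed), via alkylzinc iodide 35 (not isolated)
Conditions: Zn dust (BrCH2CH2Br/TMSCl-activated), THF/DMA, 30 °C; then syringe-pump addition to Pd2(dba)3 (cat.), SPhos, THF, 45 °C (about 1 mM)
Reagents that add atoms: none
Why: Activated zinc should insert into the primary C3–I bond under conditions that leave the unactivated alkenyl C4–I bond, the esters and the lactone untouched, giving 35; Pd(0) then adds oxidatively to the Z-alkenyl iodide, intramolecular transmetalation gives an eleven-membered alkyl(alkenyl)palladacycle and reductive elimination forms C3–C4. The closest known reaction type is the alkyl–alkenyl Negishi coupling, with B-alkyl Suzuki macrocyclisations as the ring-size analogy. The ten-membered carbocycle is closed by C(sp3)–C(sp2) reductive elimination at C4, with the C4=C5 olefin endocyclic and its Z geometry retained. No stereocentre is formed, so C6–C9 pass through unchanged. The step needs cyclisation to outrun oligomerisation, β-hydride elimination and Heck-type insertion into C11=C13; slow addition at high dilution, a bulky electron-rich biarylphosphine that speeds reductive elimination, and the chain folding imposed by the trans-lactone and the Z C1=C10 olefin should secure this. The C3 zinc reagent lacks a leaving group in the β-position and, without a copper salt, is not expected to attack the α-methylene lactone.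

Step 23
Reactants: 36 bis-silyl ether of the target
Product: 37 CNP0220567.2 (target)
Conditions: HF·pyridine, pyridine, THF, 0 °C to rt
Reagents that add atoms: none
Why: Buffered fluoride desilylation should remove the primary allylic TBS ether and the tertiary TES ether without affecting the esters, the α-methylene lactone or the olefins.

**Compound list**

1 | but-3-yn-1-ol | C#CCCO | starting material
2 | 1-[(but-3-yn-1-yloxy)methyl]-4-methoxybenzene | C#CCCOCc1ccc(OC)cc1 | intermediate
3 | paraformaldehyde (formaldehyde) | C=O | starting material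
4 | {4-[(4-methoxybenzyl)oxy]but-1-yn-1-yl}lithium | [Li]C#CCCOCc1ccc(OC)cc1 | intermediate
5 | 5-[(4-methoxybenzyl)oxy]pent-2-yn-1-ol | OCC#CCCOCc1ccc(OC)cc1 | intermediate
6 | (Z)-5-[(4-methoxybenzyl)oxy]-2-(tributylstannyl)pent-2-en-1-ol | OC/C([Sn](CCCC)(CCCC)CCCC)=C/CCOCc1ccc(OC)cc1 | intermediate
7 | (Z)-2-iodo-5-[(4-methoxybenzyl)oxy]pent-2-en-1-ol | OC/C(I)=C/CCOCc1ccc(OC)cc1 | intermediate
8 | (Z)-tert-butyl({2-iodo-5-[(4-methoxybenzyl)oxy]pent-2-en-1-yl}oxy)dimethylsilane | CC(C)(C)[Si](C)(C)OC/C(I)=C/CCOCc1ccc(OC)cc1 | intermediate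
9 | (S)-but-3-ene-1,2-diol | OC[C@@H](O)C=C | starting material
10 | (4S)-2-(4-methoxyphenyl)-4-vinyl-1,3-dioxolane (both C2 epimers) | C=C[C@H]1COC(c2ccc(OC)cc2)O1 | intermediate
11 | (S)-2-[(4-methoxybenzyl)oxy]but-3-en-1-ol | C=C[C@H](OCc1ccc(OC)cc1)CO | intermediate
12 | (S)-2-[(4-methoxybenzyl)oxy]but-3-enal | C=C[C@H](OCc1ccc(OC)cc1)C=O | intermediate
13 | alkenyllithium from 8 (lithium in place of iodine; geometry retained) | [Li]/C(CO[Si](C)(C)C(C)(C)C)=C\CCOCc1ccc(OC)cc1 | intermediate
14 | alkenylmagnesium bromide from 13 (geometry retained) | Br[Mg]/C(CO[Si](C)(C)C(C)(C)C)=C\CCOCc1ccc(OC)cc1 | intermediate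
15 | (3S,4S,5Z)-5-{[(tert-butyldimethylsilyl)oxy]methyl}-3,8-bis[(4-methoxybenzyl)oxy]octa-1,5-dien-4-ol | C=C[C@H](OCc1ccc(OC)cc1)[C@@H](O)/C(CO[Si](C)(C)C(C)(C)C)=C\CCOCc1ccc(OC)cc1 | intermediate
16 | 2-(bromomethyl)acrylic acid | C=C(CBr)C(=O)O | starting material
17 | 2-(bromomethyl)acryloyl chloride | C=C(CBr)C(Cl)=O | intermediate
18 | (3S,4S,5Z)-5-{[(tert-butyldimethylsilyl)oxy]methyl}-3,8-bis[(4-methoxybenzyl)oxy]octa-1,5-dien-4-yl 2-(bromomethyl)acrylate | C=C[C@H](OCc1ccc(OC)cc1)[C@@H](OC(=O)C(=C)CBr)/C(CO[Si](C)(C)C(C)(C)C)=C\CCOCc1ccc(OC)cc1 | intermediate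
19 | (5S,6S)-3-(bromomethyl)-6-[(Z)-1-{[(tert-butyldimethylsilyl)oxy]methyl}-4-[(4-methoxybenzyl)oxy]but-1-en-1-yl]-5-[(4-methoxybenzyl)oxy]-5,6-dihydro-2H-pyran-2-one | BrCC1=C[C@H](OCc2ccc(OC)cc2)[C@@H](OC1=O)/C(CO[Si](C)(C)C(C)(C)C)=C\CCOCc2ccc(OC)cc2 | intermediate
20 | but-2-yn-1-ol | CC#CCO | starting material
21 | cyclic sodium alkenylalanate from 20 (Al on C3; O–Al chelate) | CC1=CCO[Al-]1(OCCOC)OCCOC.[Na+] | intermediate
22 | (Z)-3-iodobut-2-en-1-ol | C/C(I)=C/CO | intermediate
23 | (Z)-3-iodobut-2-enal | C/C(I)=C/C=O | intermediate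
24 | allylzinc bromide from 19 (ZnBr in place of Br) | Br[Zn]CC1=C[C@H](OCc2ccc(OC)cc2)[C@@H](OC1=O)/C(CO[Si](C)(C)C(C)(C)C)=C\CCOCc2ccc(OC)cc2 | intermediate
25 | δ-lactone adduct: (5S,6S)-3-methylenetetrahydropyran-2-one with the (Z)-1-hydroxy-3-iodobut-2-en-1-yl group at C4 trans to 5-OPMB; target C6 and C7 configured as in 37 | C=C1C(=O)O[C@@H](/C(CO[Si](C)(C)C(C)(C)C)=C\CCOCc2ccc(OC)cc2)[C@@H](OCc2ccc(OC)cc2)[C@@H]1[C@H](O)/C=C(/C)I | intermediate
26 | (4S,5S)-4-[(1S,2S,3Z)-3-{[(tert-butyldimethylsilyl)oxy]methyl}-2-hydroxy-1,6-bis[(4-methoxybenzyl)oxy]hex-3-en-1-yl]-5-[(Z)-2-iodoprop-1-en-1-yl]-3-methylenedihydrofuran-2(3H)-one | C=C1C(=O)O[C@H](/C=C(/C)I)[C@H]1[C@H](OCc2ccc(OC)cc2)[C@@H](O)/C(CO[Si](C)(C)C(C)(C)C)=C\CCOCc2ccc(OC)cc2 | intermediate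
27 | 2-hydroxy-2-methylpropanoic acid | CC(C)(O)C(=O)O | starting material
28 | triethylsilyl 2-methyl-2-[(triethylsilyl)oxy]propanoate | CC[Si](CC)(CC)OC(C)(C)C(=O)O[Si](CC)(CC)CC | intermediate
29 | 2-methyl-2-[(triethylsilyl)oxy]propanoyl chloride | CC[Si](CC)(CC)OC(C)(C)C(Cl)=O | intermediate
30 | 26 acylated at the C9 hydroxyl with the 2-methyl-2-(triethylsilyloxy)propanoyl group | C=C1C(=O)O[C@H](/C=C(/C)I)[C@H]1[C@H](OCc2ccc(OC)cc2)[C@@H](OC(=O)C(C)(C)O[Si](CC)(CC)CC)/C(CO[Si](C)(C)C(C)(C)C)=C\CCOCc2ccc(OC)cc2 | intermediate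
31 | C3,C8-diol from 30 (both PMB ethers removed) | C=C1C(=O)O[C@H](/C=C(/C)I)[C@H]1[C@H](O)[C@@H](OC(=O)C(C)(C)O[Si](CC)(CC)CC)/C(CO[Si](C)(C)C(C)(C)C)=C\CCO | intermediate
32 | C3 primary iodide with free C8 hydroxyl | C=C1C(=O)O[C@H](/C=C(/C)I)[C@H]1[C@H](O)[C@@H](OC(=O)C(C)(C)O[Si](CC)(CC)CC)/C(CO[Si](C)(C)C(C)(C)C)=C\CCI | intermediate
33 | isobutyric anhydride | CC(C)C(=O)OC(=O)C(C)C | starting material
34 | seco bis-iodide (C8 isobutyrate, C9 silyloxy-isobutyrate, C14 OTBS, C3 alkyl iodide, C4 Z-alkenyl iodide) | C=C1C(=O)O[C@H](/C=C(/C)I)[C@H]1[C@H](OC(=O)C(C)C)[C@@H](OC(=O)C(C)(C)O[Si](CC)(CC)CC)/C(CO[Si](C)(C)C(C)(C)C)=C\CCI | intermediate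
35 | alkylzinc iodide from 34 (ZnI at C3; alkenyl iodide intact) | C=C1C(=O)O[C@H](/C=C(/C)I)[C@H]1[C@H](OC(=O)C(C)C)[C@@H](OC(=O)C(C)(C)O[Si](CC)(CC)CC)/C(CO[Si](C)(C)C(C)(C)C)=C\CC[Zn]I | intermediate
36 | bis-silyl ether of the target: (1(10)Z,4Z,6R,7S,8S,9S)-germacradien-6,12-olide with C14 OTBS and C9 2-methyl-2-(triethylsilyloxy)propanoate | C=C1C(=O)O[C@@H]2/C=C(/C)CC/C=C(/CO[Si](C)(C)C(C)(C)C)[C@H](OC(=O)C(C)(C)O[Si](CC)(CC)CC)[C@@H](OC(=O)C(C)C)[C@@H]12 | intermediate
37 | CNP0220567.2: (1(10)Z,4Z,6R,7S,8S,9S)-8-isobutyryloxy-9-(2-hydroxy-2-methylpropanoyloxy)-14-hydroxygermacra-1(10),4,11(13)-trien-6,12-olide | C=C1C(=O)O[C@@H]2/C=C(/C)CC/C=C(/CO)[C@H](OC(=O)C(C)(C)O)[C@@H](OC(=O)C(C)C)[C@@H]12 | target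

**Step count and risks**

Total step count: 23. Longest linear sequence: 16 steps (steps 1–5, 9–11, 14, 15, 18–23).

The three steps most likely to fail:

Step 22 (macrocyclisation). The ten-membered Z,Z-diene may form too slowly, so that intermolecular coupling to oligomers, β-hydride elimination or protonation of the organometallic to open-chain reduced material, and insertion of the alkenylpalladium into the C11=C13 acrylate take over; zinc insertion into the alkenyl iodide would also erode the material. The fallback is a nickel-catalysed reductive cross-electrophile macrocyclisation of the two carbon–iodine bonds (NiBr2·glyme, 4,4′-di-tert-butyl-2,2′-bipyridine, manganese powder, DMA, high dilution), which joins the alkyl and alkenyl iodides directly without a preformed organozinc. It sets out from 34 and comes back to the route at 36, and it makes no new compound (F0).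

Step 14 (Barbier allylation). Addition at the hindered ring carbon C7 may be slow, so that protonation of the allylzinc or 1,4-elimination of the C8 alkoxide competes; the iodoenal may be reduced or isomerise from Z to E; and simple or facial diastereoselection may erode in the aqueous, loosely organised transition state. The fallback replaces the zinc reagent by a boron reagent with a rigid closed transition state: copper-catalysed borylation of 19 (B2pin2, CuCl, KOAc, DMF) should give the pinacol allylboronate F1, and its Lewis-acid-catalysed allylboration of 23 (Sc(OTf)3, toluene, low temperature) followed by hydrolytic work-up should give 25, where the route resumes.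

Step 9 (chelation-controlled addition). The Felkin–Anh pathway may compete with the chelate and lower the selectivity at C9, and the basic organometallic may epimerise or conjugate the β,γ-unsaturated α-alkoxy aldehyde. The fallback corrects C9 after the coupling: the product from 8 and 12 is taken as a mixture of 15 and its C4 epimer F2, oxidised with Dess–Martin periodinane to the enone F3, and reduced under non-chelating Felkin–Anh control (K-Selectride, THF, −78 °C) or with an oxazaborolidine (CBS) catalyst, which should return the 3,4-syn alcohol 15.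

**Further compounds**

F0 | step 22 | none | none
F1 | step 14 | pinacol allylboronate from 19 (Bpin in place of Br) | CC1(C)OB(CC2=C[C@H](OCc3ccc(OC)cc3)[C@@H](OC2=O)/C(CO[Si](C)(C)C(C)(C)C)=C\CCOCc3ccc(OC)cc3)OC1(C)C
F2 | step 9 | (3S,4R,5Z)-5-{[(tert-butyldimethylsilyl)oxy]methyl}-3,8-bis[(4-methoxybenzyl)oxy]octa-1,5-dien-4-ol (C4 epimer of 15) | C=C[C@H](OCc1ccc(OC)cc1)[C@H](O)/C(CO[Si](C)(C)C(C)(C)C)=C\CCOCc1ccc(OC)cc1
F3 | step 9 | (3S,5Z)-5-{[(tert-butyldimethylsilyl)oxy]methyl}-3,8-bis[(4-methoxybenzyl)oxy]octa-1,5-dien-4-one | C=C[C@H](OCc1ccc(OC)cc1)C(=O)/C(CO[Si](C)(C)C(C)(C)C)=C\CCOCc1ccc(OC)cc1
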